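## Retrosynthetic overview

- Target 12 comes from flavanone 11 by removal of two MOM ethers; 11 is cut across ring C at C2–C3 and O1–C8a into enol silane 7 (ring A) and aldehyde 9 (ring B).
- Enabling feature: in ring A, C8a is ortho to the C4 carbonyl and meta to both oxygen-bearing carbons C5 and C7, so a fluorine at C8a is an activated leaving group, while the C3 methyl of the same ketone is the enol donor. Compound 7 is thus a benzo-fused 1-fluoro-3-silyloxy-1,3-diene that takes up the C=O of 9 as C2 and O1.
- 7 comes from 5-fluororesorcinol by C-acylation, MOM protection, bromination at the future C8, Stille prenylation and enol silylation; 9 comes from 3-bromo-4-methoxybenzaldehyde by Stille prenylation.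
- Ring order: rings A and B are bought; ring C is the only ring formed, in step 7, which also sets the single stereocentre C2.

Key step: step 7

Assumption: the oxazaborolidinone made from N-tosyl-(R)-tryptophan is taken to direct the enol silane to the Si face of aldehyde 9 (giving 2S); if the sense proves opposite, the catalyst from the (S)-amino acid is used instead.

## Route

Step 1
Reactants: 1 5-fluorobenzene-1,3-diol (5-fluororesorcinol)
Product: 2 1-(2-fluoro-4,6-dihydroxyphenyl)ethan-1-one
Conditions: AcOH (1.2 equiv), BF3·OEt2 (as solvent), 85 °C; aqueous work-up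
Reagents that add atoms: acetic acid, CC(=O)O
Why: Friedel–Crafts C-acylation in which the two hydroxyls direct the acylium ion to the ring carbon para to one OH and ortho to the other (as with resorcinol itself), which here is also ortho to fluorine, and the deactivated ketone product should resist a second acylation.

Step 2
Reactants: 2 1-(2-fluoro-4,6-dihydroxyphenyl)ethan-1-one
Product: 3 1-[2-fluoro-4,6-bis(methoxymethoxy)phenyl]ethan-1-one
Conditions: MOMCl (2.5 equiv), NaH (2.5 equiv), DMF, 0 → 20 °C
Reagents that add atoms: chloromethyl methyl ether, COCCl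
Why: Williamson-type O-alkylation of both phenoxides, the sodium salt in DMF being reactive enough to alkylate the hydrogen-bonded ortho hydroxyl as well.

Step 3
Reactants: 3 1-[2-fluoro-4,6-bis(methoxymethoxy)phenyl]ethan-1-one
Product: 4 1-[3-bromo-2-fluoro-4,6-bis(methoxymethoxy)phenyl]ethan-1-one
Conditions: NBS (1.05 equiv), MeCN, 0 → 20 °C, dark
Reagents that add atoms: N-bromosuccinimide, O=C1CCC(=O)N1Br
Why: Electrophilic aromatic bromination at the carbon para to the 6-OMOM and ortho to the 4-OMOM group (the future C8), which should be favoured over the more hindered carbon flanked by both ethers, as in the C5 bromination of 2,4-dialkoxyacetophenones.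

Step 4
Reactants: 4 1-[3-bromo-2-fluoro-4,6-bis(methoxymethoxy)phenyl]ethan-1-one; 5 tributyl(3-methylbut-2-en-1-yl)stannane
Product: 6 1-[2-fluoro-4,6-bis(methoxymethoxy)-3-(3-methylbut-2-en-1-yl)phenyl]ethan-1-one
Conditions: Pd(PPh3)4 (5 mol%), DMF, 90 °C
Reagents that add atoms: none
Why: Stille coupling in which the allylpalladium intermediate equilibrates through its η3 form and reductive elimination at the unsubstituted terminus should give the linear prenyl arene, with ketone, aryl fluoride and MOM ethers inert.

Step 5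
Reactants: 6 1-[2-fluoro-4,6-bis(methoxymethoxy)-3-(3-methylbut-2-en-1-yl)phenyl]ethan-1-one
Product: 7 trimethyl({1-[2-fluoro-4,6-bis(methoxymethoxy)-3-(3-methylbut-2-en-1-yl)phenyl]ethenyl}oxy)silane
Conditions: LiN(SiMe3)2 (1.1 equiv) added to 6 and Me3SiCl (1.3 equiv), THF, −78 °C (in situ quench); non-aqueous work-up (pentane, filtration), used crude
Reagents that add atoms: chlorotrimethylsilane, C[Si](C)(C)Cl
Why: Kinetic deprotonation of the only enolisable position (the acetyl methyl) with O-silylation of the enolate as it forms, the hindered amide base being too weak a nucleophile to attack the aryl fluoride.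

Step 6
Reactants: 8 3-bromo-4-methoxybenzaldehyde; 5 tributyl(3-methylbut-2-en-1-yl)stannane
Product: 9 4-methoxy-3-(3-methylbut-2-en-1-yl)benzaldehyde
Conditions: Pd(PPh3)4 (5 mol%), DMF, 90 °C
Reagents that add atoms: none
Why: Stille coupling of an activated aryl bromide, which tolerates the free aldehyde and should again deliver the linear prenyl group.

Step 7
Reactants: 7 trimethyl({1-[2-fluoro-4,6-bis(methoxymethoxy)-3-(3-methylbut-2-en-1-yl)phenyl]ethenyl}oxy)silane; 9 4-methoxy-3-(3-methylbut-2-en-1-yl)benzaldehyde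
Product: 11 (2S)-5,7-bis(methoxymethoxy)-2-[4-methoxy-3-(3-methylbut-2-en-1-yl)phenyl]-8-(3-methylbut-2-en-1-yl)-2,3-dihydro-4H-chromen-4-one, via silyl ether 10 (not isolated)
Conditions: (R)-2-butyl-4-(indol-3-ylmethyl)-3-tosyl-1,3,2-oxazaborolidin-5-one (20 mol%, from N-tosyl-(R)-tryptophan and BuB(OH)2), EtCN, −78 °C until 9 is consumed; then nBu4N[Ph3SiF2] (0.4 equiv), THF, −78 → 20 °C
Reagents that add atoms: none
Why: The boron Lewis acid activates aldehyde 9 for an open Mukaiyama aldol addition of 7 that forms C2–C3 and passes the trimethylsilyl group to the new oxygen (10); fluoride then unmasks the C2 alkoxide, which adds to C8a and expels fluoride through a Meisenheimer intermediate stabilised by the C4 carbonyl, and the expelled fluoride desilylates the next molecule of 10, so that Me3SiF is the only by-product. The closest known reaction types are the oxazaborolidinone-catalysed Mukaiyama aldol and aldol–dihydropyranone annulation of aldehydes with silyl enol ethers and 1-methoxy-3-silyloxydienes, the fluoride-catalysed condensation of silyl ethers with activated aryl fluorides, and the base-mediated closure of 3-hydroxy-1-(2-fluoroaryl)propan-1-ones to chroman-4-ones. Ring C closes by 6-exo-trig attack of O1 on C8a followed by loss of fluoride. The C2 stereocentre is set in the aldol stage by the catalyst, whose indole ring shields one face of the boron-bound aldehyde so that the enol silane adds to the Si face, and it enters the ring with retention because the C2–O bond is never broken. The step needs attack at C8a and not at C5, and it must avoid retro-aldol or dehydration of the aldolate. Fluoride is a far better leaving group than methoxymethoxide and sits ortho to the carbonyl and meta to both ring oxygens, and the silyl ether keeps the aldolate masked until the cold fluoride chain releases it only transiently next to its electrophile.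

Step 8
Reactants: 11 (2S)-5,7-bis(methoxymethoxy)-2-[4-methoxy-3-(3-methylbut-2-en-1-yl)phenyl]-8-(3-methylbut-2-en-1-yl)-2,3-dihydro-4H-chromen-4-one
Product: 12 (2S)-5,7-dihydroxy-2-[4-methoxy-3-(3-methylbut-2-en-1-yl)phenyl]-8-(3-methylbut-2-en-1-yl)-2,3-dihydro-4H-chromen-4-one
Conditions: 3 M aq. HCl, MeOH, 40 °C, short reaction time
Reagents that add atoms: none
Why: Acid-catalysed acetal exchange should cleave both MOM ethers while the aryl methyl ether, the two trisubstituted alkenes and the C2 stereocentre (labile only to base, through ring opening to the chalcone) survive brief mild acid.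

## Compound list

1 | 5-fluorobenzene-1,3-diol | Oc1cc(O)cc(F)c1 | starting material
2 | 1-(2-fluoro-4,6-dihydroxyphenyl)ethan-1-one | CC(=O)c1c(O)cc(O)cc1F | intermediate
3 | 1-[2-fluoro-4,6-bis(methoxymethoxy)phenyl]ethan-1-one | CC(=O)c1c(OCOC)cc(OCOC)cc1F | intermediate
4 | 1-[3-bromo-2-fluoro-4,6-bis(methoxymethoxy)phenyl]ethan-1-one | CC(=O)c1c(OCOC)cc(OCOC)c(Br)c1F | intermediate
5 | tributyl(3-methylbut-2-en-1-yl)stannane | CCCC[Sn](CCCC)(CCCC)CC=C(C)C | starting material
6 | 1-[2-fluoro-4,6-bis(methoxymethoxy)-3-(3-methylbut-2-en-1-yl)phenyl]ethan-1-one | CC(=O)c1c(OCOC)cc(OCOC)c(CC=C(C)C)c1F | intermediate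
7 | trimethyl({1-[2-fluoro-4,6-bis(methoxymethoxy)-3-(3-methylbut-2-en-1-yl)phenyl]ethenyl}oxy)silane | C=C(O[Si](C)(C)C)c1c(OCOC)cc(OCOC)c(CC=C(C)C)c1F | intermediate
8 | 3-bromo-4-methoxybenzaldehyde | COc1ccc(C=O)cc1Br | starting material
9 | 4-methoxy-3-(3-methylbut-2-en-1-yl)benzaldehyde | COc1ccc(C=O)cc1CC=C(C)C | intermediate
10 | (3S)-1-[2-fluoro-4,6-bis(methoxymethoxy)-3-(3-methylbut-2-en-1-yl)phenyl]-3-[4-methoxy-3-(3-methylbut-2-en-1-yl)phenyl]-3-(trimethylsilyloxy)propan-1-one | COc1ccc([C@@H](O[Si](C)(C)C)CC(=O)c2c(OCOC)cc(OCOC)c(CC=C(C)C)c2F)cc1CC=C(C)C | intermediate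
11 | (2S)-5,7-bis(methoxymethoxy)-2-[4-methoxy-3-(3-methylbut-2-en-1-yl)phenyl]-8-(3-methylbut-2-en-1-yl)-2,3-dihydro-4H-chromen-4-one | COc1ccc([C@@H]2CC(=O)c3c(OCOC)cc(OCOC)c(CC=C(C)C)c3O2)cc1CC=C(C)C | intermediate
12 | (2S)-5,7-dihydroxy-2-[4-methoxy-3-(3-methylbut-2-en-1-yl)phenyl]-8-(3-methylbut-2-en-1-yl)-2,3-dihydro-4H-chromen-4-one | COc1ccc([C@@H]2CC(=O)c3c(O)cc(O)c(CC=C(C)C)c3O2)cc1CC=C(C)C | target

## Step count and risks

Total step count: 8. Longest linear sequence: 7 steps (steps 1–5, 7 and 8).

Steps most likely to fail: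

1. Step 7. The enantiomeric purity may erode, either through incomplete facial control in the aldol stage with the doubly ortho-substituted enol silane or through retro-aldol scrambling or dehydration of the unmasked aldolate before it closes onto C8a. The fallback obtains the stereocentre by resolution instead of induction. It sets out from 6 and 9: the lithium enolate of 6 (LiN(SiMe3)2, THF, −78 °C) would add to 9 to give, as its lithium alkoxide, racemic 1-[2-fluoro-4,6-bis(methoxymethoxy)-3-(3-methylbut-2-en-1-yl)phenyl]-3-hydroxy-3-[4-methoxy-3-(3-methylbut-2-en-1-yl)phenyl]propan-1-one F1. On warming with added DMF this should close by the same fluoride displacement to racemic 5,7-bis(methoxymethoxy)-2-[4-methoxy-3-(3-methylbut-2-en-1-yl)phenyl]-8-(3-methylbut-2-en-1-yl)-2,3-dihydro-4H-chromen-4-one F2. Kinetic resolution by asymmetric transfer hydrogenation (RuCl(TsDPEN)(p-cymene), the antipode that reduces the 2R ketone, HCO2H/Et3N, EtOAc, 23 °C) would turn the unwanted enantiomer into (2R,4R)-5,7-bis(methoxymethoxy)-2-[4-methoxy-3-(3-methylbut-2-en-1-yl)phenyl]-8-(3-methylbut-2-en-1-yl)-3,4-dihydro-2H-chromen-4-ol F3, which is separated. The unreduced 2S ketone comes back to the route at 11.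

2. Step 3. Bromine may enter at the carbon flanked by the two ether oxygens (the future C6) or at the acetyl methyl group instead of at the future C8. The fallback installs the prenyl group by an aromatic Claisen rearrangement and sets out from 2. Selective alkylation of the non-chelated 4-hydroxyl (3-chloro-3-methylbut-1-yne, DBU, CuCl2 cat., MeCN, 0 °C) would give 1-{2-fluoro-6-hydroxy-4-[(2-methylbut-3-yn-2-yl)oxy]phenyl}ethan-1-one F4. MOM protection (MOMCl, NaH, DMF) would give 1-{2-fluoro-6-(methoxymethoxy)-4-[(2-methylbut-3-yn-2-yl)oxy]phenyl}ethan-1-one F5. Semi-hydrogenation (H2, Pd/CaCO3 poisoned with Pb(OAc)2, quinoline, EtOAc) would give 1-{2-fluoro-6-(methoxymethoxy)-4-[(2-methylbut-3-en-2-yl)oxy]phenyl}ethan-1-one F6. Claisen rearrangement (N,N-diethylaniline, 130 °C) should go to the less hindered ortho carbon next to fluorine and give 1-[2-fluoro-4-hydroxy-6-(methoxymethoxy)-3-(3-methylbut-2-en-1-yl)phenyl]ethan-1-one F7. A second MOM protection (MOMCl, NaH, DMF) comes back to the route at 6.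

3. Step 4. Allylic transposition during transfer of the prenyl group from tin to palladium may give the 1,1-dimethylallyl arene, and slow oxidative addition at the doubly ortho-substituted bromide may lead to protodebromination. The fallback transfers an unsubstituted allyl group and builds the trisubstituted alkene afterwards; it sets out from 4. Stille coupling with allyltributylstannane (Pd(PPh3)4, DMF, 90 °C) would give 1-[2-fluoro-4,6-bis(methoxymethoxy)-3-(prop-2-en-1-yl)phenyl]ethan-1-one F8. Cross-metathesis with 2-methylbut-2-ene (second-generation Grubbs catalyst, CH2Cl2, 40 °C) comes back to the route at 6.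

Further compounds
F1 | step 7 | racemic 1-[2-fluoro-4,6-bis(methoxymethoxy)-3-(3-methylbut-2-en-1-yl)phenyl]-3-hydroxy-3-[4-methoxy-3-(3-methylbut-2-en-1-yl)phenyl]propan-1-one | COc1ccc(C(O)CC(=O)c2c(OCOC)cc(OCOC)c(CC=C(C)C)c2F)cc1CC=C(C)C
F2 | step 7 | racemic 5,7-bis(methoxymethoxy)-2-[4-methoxy-3-(3-methylbut-2-en-1-yl)phenyl]-8-(3-methylbut-2-en-1-yl)-2,3-dihydro-4H-chromen-4-one | COc1ccc(C2CC(=O)c3c(OCOC)cc(OCOC)c(CC=C(C)C)c3O2)cc1CC=C(C)C
F3 | step 7 | (2R,4R)-5,7-bis(methoxymethoxy)-2-[4-methoxy-3-(3-methylbut-2-en-1-yl)phenyl]-8-(3-methylbut-2-en-1-yl)-3,4-dihydro-2H-chromen-4-ol | COc1ccc([C@H]2C[C@@H](O)c3c(OCOC)cc(OCOC)c(CC=C(C)C)c3O2)cc1CC=C(C)C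
F4 | step 3 | 1-{2-fluoro-6-hydroxy-4-[(2-methylbut-3-yn-2-yl)oxy]phenyl}ethan-1-one | CC(=O)c1c(O)cc(OC(C)(C)C#C)cc1F
F5 | step 3 | 1-{2-fluoro-6-(methoxymethoxy)-4-[(2-methylbut-3-yn-2-yl)oxy]phenyl}ethan-1-one | CC(=O)c1c(OCOC)cc(OC(C)(C)C#C)cc1F
F6 | step 3 | 1-{2-fluoro-6-(methoxymethoxy)-4-[(2-methylbut-3-en-2-yl)oxy]phenyl}ethan-1-one | CC(=O)c1c(OCOC)cc(OC(C)(C)C=C)cc1F
F7 | step 3 | 1-[2-fluoro-4-hydroxy-6-(methoxymethoxy)-3-(3-methylbut-2-en-1-yl)phenyl]ethan-1-one | CC(=O)c1c(OCOC)cc(O)c(CC=C(C)C)c1F
F8 | step 4 | 1-[2-fluoro-4,6-bis(methoxymethoxy)-3-(prop-2-en-1-yl)phenyl]ethan-1-one | CC(=O)c1c(OCOC)cc(OCOC)c(CC=C)c1F
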